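## The problem

Compound 20 is a 3,3''-biflavanone: two 2-(4-methoxyphenyl)chroman-4-one units joined by one single bond between C3 and C3''. Both of these carbons are tertiary, α to a ketone and β to a ring oxygen. The four contiguous stereocentres C2, C3, C3'' and C2'' are all R. In each pyranone ring the aryl group on C2 and the substituent on C3 are cis. The C2–C3–C3''–C2'' core is twofold symmetric, but the two A rings are not (5,7-dihydroxy in unit 1, 5-hydroxy-7-methoxy in unit 2).

The cis arrangement is the less stable one. Base enolises C3 or opens the ring by retro-oxa-Michael reaction, and acid ionises the 4-methoxybenzylic C2–O1 bond; both paths lead to the trans series. The centres therefore have to be set under kinetic control, and the late steps must avoid free base and long contact with acid.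

C3 and C3'' can be fixed together if their bond is made in a symmetric dimerisation. C2 and C2'' can then be set relative to them only if each is held in a small ring with C3 and C3''. Three phenols (two of them chelated to a carbonyl) have to be told apart from three aryl methyl ethers, and the 7-OH/7''-OMe difference breaks the symmetry.

The enabling feature is the chain C2–C3–C3''–C2'', with carbonyl carbon C4 on C3 and C4'' on C3'', and an aryl group and an oxygen on C2 and on C2''. This is the skeleton of an 8–8' (β–β) dimer of 4-hydroxycinnamic acid. If the oxygen on C2 is acylated by C4'' and the oxygen on C2'' by C4, the result is a cis-fused 2,6-diaryl-3,7-dioxabicyclo[3.3.0]octane-4,8-dione. Its exo,exo isomer has the relative configuration of 20 at all four centres.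

## Retrosynthesis

**20 ⇒ 19 (O–benzyl twice, O5''–CH3).** The last step should be one mild dealkylation. Unit 1, which ends as a 5,7-diol, carries benzyl ethers in 19. Unit 2 carries methyl ethers, of which only the 5''-methyl can chelate a Lewis acid to the C4'' carbonyl. The forward reaction must cleave these three ethers and leave the 7''- and both 4'-methyl ethers and the four stereocentres alone.

**19 ⇒ 18 (O1–C8a and O1''–C8a'').** The neighbouring cut, O1–C2, would mean oxa-Michael closure of a chalcone or substitution at the benzylic carbon. Both lose the C2 configuration and end in the trans series. Cutting the aryl–oxygen bond keeps both C2–O bonds intact, so the cis relation only has to be carried through. The precursor 18 is an open bis(β-hydroxy ketone) with a fluorine ortho to each ketone. The forward reaction is a double intramolecular SNAr that has to outrun retro-aldol cleavage.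

**18 ⇒ 16 + 14, and 16 ⇒ 9 + 12 (C4''–C4a'' and C4–C4a).** The two ketones are read as lactone carbonyls that have each accepted one aryl anion.
- Aryl anion addition (via aryllithiums 17 and 15) is preferred to Friedel–Crafts acylation, which would need acid at a 4-methoxybenzylic ether.
- The two carbonyls of 9 are homotopic, so only mono- against bis-addition has to be controlled. The two different A rings enter here, one after the other.
- The bromides 12 (from 11, from 10) and 14 (from 13) fix the position of the metal between fluorine and oxygen. Direct deprotonation would leave this open.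

**9 ⇒ 8 (two O–CH3).** The phenols needed for the oxidative coupling become the 4'-methyl ethers of 20. The forward reaction must not generate a free 4-phenoxide, which could open the benzylic lactone.

**8 ⇒ 6 (C3–C3'', O–C2, O–C2''; key step).** All three skeletal bonds of the core and both lactone rings are cut at once, which leads back to two 4-hydroxycinnamate units. Joining them through trans-cyclohexane-1,2-diol makes the coupling intramolecular and supplies the only source of absolute configuration. The diol leaves again during lactonisation. The precursor 6 has no stereocentre outside the tether. The forward reaction must give 8–8' coupling in one absolute sense.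

**6 ⇒ 5 ⇒ 3 + 4, and 3 ⇒ 1.** These are ester bonds and silyl ethers. The phenol of 1 is masked so that only the diol 4 is acylated.

## Roads not taken

**Alternative 1:** Both pyran rings are taken apart at O1–C2, C3–C4, O1''–C2'' and C3''–C4''. This leaves 2,5-bis(4-methoxyphenyl)furan A1, which already holds C2–C3–C3''–C2'', and two ortho-quinone methides made from the salicyl alcohol A2. In the forward direction a chiral phosphoric acid such as 3,3'-bis(2,4,6-triisopropylphenyl)-1,1'-binaphthyl-2,2'-diyl hydrogen phosphate, in the enantiomer that leads to the all-R series, ionises A2, and two [4+2] additions across the furan double bonds give the furan-bridged bis-ketal A3.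
- Merits: four bonds, both rings and all four centres come from flat, cheap partners in one operation, and the A rings are attached at once.
- Weak points: after the first addition the second face is decided by the existing centres as much as by the catalyst. A3 has C4 and C4'' as CH2 and C2 and C2'' as ketal carbons, so both ketal C–O bonds must be reduced with defined delivery of hydride and both benzylic methylenes oxidised beside electron-rich rings and other benzylic C–H bonds. As drawn, A3 carries the same benzyloxy pattern on both A rings, so the 7''-methyl ether still needs two different quinone methides or a late statistical methylation.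
- Comparison: this road is more convergent than the chosen one, which needs steps 9 to 11 to attach the A rings. The chosen plan has C4 and C4'' at the ketone level from the start, fixes C2 and C2'' in the key step and needs no redox chemistry at the end.

**Alternative 2:** Only C2–C3 of unit 1 is cut. The precursor is the α-diazo ketone A4, whose diazo carbon carries a flavon-3-yl group and whose aryl ketone carries a 4-methoxybenzyl ether. Rh2(S-DOSP)4, dirhodium tetrakis[(S)-N-(dodecylbenzenesulfonyl)prolinate], forms the carbenoid of divalent rhodium, which inserts into the benzylic C–H bond and closes the pyranone to the cis product A5.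
- Merits: the two units differ from the outset, so there is no statistical step, and the sense of induction is set by the catalyst.
- Weak points: the ether oxygen can attack the carbenoid and give an oxonium ylide that shifts the benzyl group. The carbene sits beside a bulky chromone. A5 still has the C2''=C3'' double bond of a flavone, so two of the four centres remain to be made by syn hydrogenation of a tetrasubstituted, electron-rich double bond from one face, without touching ketones or benzyl ethers and without epimerising C3. The synthesis of A4 is long and linear.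
- Comparison: this road handles the unsymmetry better. The chosen plan sets all four centres in one step and pays for it with the mono-addition in step 9.

**Alternative 3:** The rings are cut at C3–C4 and C3''–C4'', leading to the dienyne A6, a but-2-yne-1,4-diyl bis(aryl ether) with two ortho-vinyl groups. The second-generation Grubbs catalyst closes one ring onto the alkyne and the new carbene closes the second ring, giving the 3,3''-bi(2-aryl-2H-chromene) A7.
- Merits: enyne metathesis cascades are reliable, the halves are unsymmetrical from the start, and C2 and C2'' come from a simple alkyne diol.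
- Weak points: A7 has neither the C3 and C3'' centres nor oxygen at C4 and C4''. Both must be added to a conjugated diene with benzylic regiochemistry and with hydrogen delivered to C3 anti to the aryl group, which is without close precedent. The 4-methoxyphenyl propargylic aryl ethers of A6 ionise easily. 2-Aryl-2H-chromenes can open and reclose electrocyclically, which endangers C2.
- Comparison: the ring-forming step is safer than step 4 of the chosen plan. It leaves the hard part for later, whereas the chosen key step delivers the complete stereochemical array and the right oxidation level.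

Key step: step 4

Assumption: models do not settle the sense of induction in step 4, because it depends on whether the enoates react s-cis or s-trans. The route is written for the enantiomer of the trans-diol 4 that gives the all-R dilactone 8. One calibration run settles the choice.

## Route

Step 1
Reactants: 1 (E)-4-hydroxycinnamic acid
Product: 3 (E)-3-[4-(tert-butyldimethylsilyloxy)phenyl]prop-2-enoic acid, via bis-silylated acid 2 (not isolated)
Conditions: TBSCl (2.5 equiv), imidazole, DMF, rt; then AcOH–THF–H2O, rt
Reagents that add atoms: tert-butyldimethylsilyl chloride, CC(C)(C)[Si](C)(C)Cl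
Why: Both acidic groups are silylated, then the much more labile silyl ester is hydrolysed selectively; the aryl silyl ether survives dilute acetic acid and the E double bond is not touched.

Step 2
Reactants: 3 (E)-3-[4-(tert-butyldimethylsilyloxy)phenyl]prop-2-enoic acid (2 equiv); 4 trans-cyclohexane-1,2-diol (the enantiomer that furnishes the all-R dilactone 8 in step 4)
Product: 5 trans-cyclohexane-1,2-diyl bis{(E)-3-[4-(tert-butyldimethylsilyloxy)phenyl]prop-2-enoate}
Conditions: DCC (2.2 equiv), DMAP (0.2 equiv), CH2Cl2, 0 °C to rt
Reagents that add atoms: none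
Why: Steglich esterification acylates both secondary hydroxyls with retention, since no bond to a carbinol carbon is broken; with the phenols masked no oligoesters can form.

Step 3
Reactants: 5 trans-cyclohexane-1,2-diyl bis{(E)-3-[4-(tert-butyldimethylsilyloxy)phenyl]prop-2-enoate}
Product: 6 trans-cyclohexane-1,2-diyl bis[(E)-3-(4-hydroxyphenyl)prop-2-enoate]
Conditions: Bu4NF (2.2 equiv), AcOH (2.5 equiv), THF, 0 °C
Reagents that add atoms: none
Why: Fluoride cleaves aryl silyl ethers quickly at 0 °C; acetic acid buffers the phenoxide so the cinnamate esters are neither cleaved nor transesterified.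

Step 4
Reactants: 6 trans-cyclohexane-1,2-diyl bis[(E)-3-(4-hydroxyphenyl)prop-2-enoate]
Product: 8 (1R,2R,5R,6R)-2,6-bis(4-hydroxyphenyl)-3,7-dioxabicyclo[3.3.0]octane-4,8-dione, via tethered bis(quinone methide) 7 (not isolated)
Conditions: FeCl3·6H2O (2.2 equiv), acetone–H2O 4:1, Ar, rt, slow addition of 6 to high dilution (about 1 mM)
Reagents that add atoms: water, O
Why: Proposed new method: the closest known reaction type is the FeCl3- or laccase/O2-mediated 8–8' dimerisation of free 4-hydroxycinnamic acids (ferulic, sinapic) to the same dilactones, extended here to a diester held on a chiral diol, with capture of a quinone methide by an ester carbonyl oxygen as in halolactonisation of esters. Trivalent iron removes one electron from each phenol of 6; the two phenoxyl radicals carry spin on the carbon next to the ester carbonyl (C8, the lignan β-carbon; C3 and C3'' of 20) and combine there, closing a transient eight-membered ring to give 7. In the acidic aqueous medium each quinone methide carbon (C2, C2'') is attacked 5-exo-trig by the carbonyl oxygen of the ester on the other half, water adds to the dialkoxycarbenium ion and the adduct expels the diol oxygen, so that two γ-lactones form, the eight-membered ring is cut twice and 4 is released. C3 and C3'' are set in the radical combination: in the diequatorial trans-diester the O–C–C–O torsion is gauche, the two enoate planes are twisted against each other in one sense and can meet only through the faces turned to the twofold axis, which gives the homochiral pair and not the meso pair. C2 and C2'' are set in the lactone closures: the bicyclo[3.3.0] skeleton can only be cis-fused and the aryl groups take the convex (exo) face, which is also the thermodynamic result because a 4-hydroxybenzylic lactone can reopen to the quinone methide in acid. The step needs 8–8' coupling instead of 8–5', 8–O–4' or 5–5' coupling, and reaction within one molecule; the two-carbon diol bridge lets only the two C8 atoms reach bonding distance (the geometry known from truxinate photodimerisation of 1,2-diol dicinnamates), and slow addition to high dilution suppresses coupling between molecules. The conjugated phenols of 6 are oxidised more easily than the non-conjugated phenols of 8, which protects the product.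

Step 5
Reactants: 8 (1R,2R,5R,6R)-2,6-bis(4-hydroxyphenyl)-3,7-dioxabicyclo[3.3.0]octane-4,8-dione
Product: 9 (1R,2R,5R,6R)-2,6-bis(4-methoxyphenyl)-3,7-dioxabicyclo[3.3.0]octane-4,8-dione
Conditions: MeOH (excess), PPh3, DIAD, THF, 0 °C to rt
Reagents that add atoms: methanol, CO
Why: Mitsunobu etherification methylates the phenols (pKa about 10) under nearly neutral conditions; a long-lived 4-phenoxide, which could expel the benzylic lactone oxygen as a quinone methide, is avoided. No stereocentre takes part.

Step 6
Reactants: 10 5-fluorobenzene-1,3-diol (5-fluororesorcinol)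
Product: 11 1,3-bis(benzyloxy)-5-fluorobenzene
Conditions: BnBr (2.2 equiv), K2CO3, DMF, rt to 60 °C
Reagents that add atoms: benzyl bromide, BrCc1ccccc1
Why: Williamson ether synthesis on both phenols; the fluorine is not displaced because the ring carries no acceptor group.

Step 7
Reactants: 11 1,3-bis(benzyloxy)-5-fluorobenzene
Product: 12 1,5-bis(benzyloxy)-2-bromo-3-fluorobenzene
Conditions: NBS (1.0 equiv), MeCN, 0 °C to rt
Reagents that add atoms: N-bromosuccinimide, O=C1CCC(=O)N1Br
Why: Electrophilic aromatic bromination goes ortho to one benzyloxy group and para to the other; of the positions that fulfil this, the one next to the small fluorine is favoured over the one flanked by two benzyloxy groups. This puts bromine on the carbon that must later carry lithium.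

Step 8
Reactants: 13 1-fluoro-3,5-dimethoxybenzene
Product: 14 2-bromo-1-fluoro-3,5-dimethoxybenzene
Conditions: NBS (1.0 equiv), MeCN, 0 °C to rt
Reagents that add atoms: N-bromosuccinimide, O=C1CCC(=O)N1Br
Why: Same electrophilic bromination as in step 7; resorcinol diethers are attacked para to one alkoxy group and not between the two, so the position between fluorine and methoxy is brominated.

Step 9
Reactants: 12 1,5-bis(benzyloxy)-2-bromo-3-fluorobenzene; 9 (1R,2R,5R,6R)-2,6-bis(4-methoxyphenyl)-3,7-dioxabicyclo[3.3.0]octane-4,8-dione
Product: 16 (3R,4R,5R)-4-[2,4-bis(benzyloxy)-6-fluorobenzoyl]-3-[(R)-hydroxy(4-methoxyphenyl)methyl]-5-(4-methoxyphenyl)oxolan-2-one, via aryllithium 15 (not isolated)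
Conditions: 12 (0.95 equiv), n-BuLi (0.95 equiv), THF, −78 °C; cannulated into 9 in THF, −78 °C; aq NH4Cl at −78 °C
Reagents that add atoms: none
Why: Bromine–lithium exchange gives the 2-fluoroaryllithium at a defined position (kept at −78 °C, where loss of LiF to an aryne is slow), and 1,2-addition to one of the two homotopic lactone carbonyls gives a lithium lactolate that does not collapse before the quench, as in C-aryl glycoside synthesis from lactones. The reagent is kept limiting and is added to 9 to favour mono-addition; no stereocentre is touched, and 16 is in equilibrium with its five-membered lactol.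

Step 10
Reactants: 14 2-bromo-1-fluoro-3,5-dimethoxybenzene; 16 (3R,4R,5R)-4-[2,4-bis(benzyloxy)-6-fluorobenzoyl]-3-[(R)-hydroxy(4-methoxyphenyl)methyl]-5-(4-methoxyphenyl)oxolan-2-one
Product: 18 (2R,3R)-1-[2,4-bis(benzyloxy)-6-fluorophenyl]-4-(2-fluoro-4,6-dimethoxyphenyl)-2,3-bis[(R)-hydroxy(4-methoxyphenyl)methyl]butane-1,4-dione, via aryllithium 17 (not isolated)
Conditions: 14 (2.5 equiv), n-BuLi (2.4 equiv), THF, −78 °C; then 16, −78 °C; aq NH4Cl at −78 °C
Reagents that add atoms: none
Why: Same exchange and lactone addition; the first equivalent of 17 only deprotonates the hydroxyl of 16, which closes to the lithium lactolate and masks the hindered diaryl-flanked ketone, and further reagent adds to the remaining lactone carbonyl. Both ketone carbons now carry their A ring and both benzylic oxygens are free; 18 may exist as its bis-lactol.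

Step 11
Reactants: 18 (2R,3R)-1-[2,4-bis(benzyloxy)-6-fluorophenyl]-4-(2-fluoro-4,6-dimethoxyphenyl)-2,3-bis[(R)-hydroxy(4-methoxyphenyl)methyl]butane-1,4-dione
Product: 19 (2R,3R)-5,7-bis(benzyloxy)-3-[(2R,3R)-5,7-dimethoxy-2-(4-methoxyphenyl)-4-oxo-3,4-dihydro-2H-chromen-3-yl]-2-(4-methoxyphenyl)-2,3-dihydro-4H-chromen-4-one
Conditions: KN(SiMe3)2 (2.05 equiv), 18-crown-6, THF, −78 to 0 °C; then AcOH
Reagents that add atoms: none
Why: Double intramolecular SNAr etherification: each alkoxide attacks the fluorine-bearing carbon ortho to the ketone on its own C3 (six-membered ring, Meisenheimer adduct stabilised by the carbonyl; both alkoxy groups are meta to fluorine and do not deactivate that carbon). No bond to C2, C3, C3'' or C2'' is broken, so the configuration of 9 is carried over as the cis,cis array. The hindered base is used in the exact amount and ends as KF, so none is left to enolise C3 of the product.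

Step 12
Reactants: 19 (2R,3R)-5,7-bis(benzyloxy)-3-[(2R,3R)-5,7-dimethoxy-2-(4-methoxyphenyl)-4-oxo-3,4-dihydro-2H-chromen-3-yl]-2-(4-methoxyphenyl)-2,3-dihydro-4H-chromen-4-one
Product: 20 (2R,3R)-5,7-dihydroxy-3-[(2R,3R)-5-hydroxy-7-methoxy-2-(4-methoxyphenyl)-4-oxo-3,4-dihydro-2H-chromen-3-yl]-2-(4-methoxyphenyl)-2,3-dihydro-4H-chromen-4-one
Conditions: BCl3 (excess), pentamethylbenzene, CH2Cl2, −78 to 0 °C; H2O
Reagents that add atoms: none
Why: BCl3 cleaves aryl benzyl ethers at −78 °C (pentamethylbenzene traps the benzyl cation by Friedel–Crafts alkylation) and, on warming, the one methyl ether that can chelate boron to the neighbouring C4'' carbonyl. The 7''- and both 4'-methyl ethers lack this assistance and stay.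

## Compound list

1 | (E)-4-hydroxycinnamic acid | OC(=O)/C=C/c1ccc(O)cc1 | starting material
2 | tert-butyldimethylsilyl (E)-3-[4-(tert-butyldimethylsilyloxy)phenyl]prop-2-enoate | CC(C)(C)[Si](C)(C)OC(=O)/C=C/c1ccc(O[Si](C)(C)C(C)(C)C)cc1 | intermediate (not isolated)
3 | (E)-3-[4-(tert-butyldimethylsilyloxy)phenyl]prop-2-enoic acid | OC(=O)/C=C/c1ccc(O[Si](C)(C)C(C)(C)C)cc1 | intermediate
4 | trans-cyclohexane-1,2-diol (one enantiomer, drawn without its configuration here and in 5 to 7) | OC1CCCCC1O | starting material
5 | trans-cyclohexane-1,2-diyl bis{(E)-3-[4-(tert-butyldimethylsilyloxy)phenyl]prop-2-enoate} | O=C(/C=C/c1ccc(O[Si](C)(C)C(C)(C)C)cc1)OC1CCCCC1OC(=O)/C=C/c1ccc(O[Si](C)(C)C(C)(C)C)cc1 | intermediate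
6 | trans-cyclohexane-1,2-diyl bis[(E)-3-(4-hydroxyphenyl)prop-2-enoate] | O=C(/C=C/c1ccc(O)cc1)OC1CCCCC1OC(=O)/C=C/c1ccc(O)cc1 | intermediate
7 | (3S,4S)-3,4-bis[(4-oxocyclohexa-2,5-dien-1-ylidene)methyl]octahydro-1,6-benzodioxocine-2,5-dione (trans-fused) | O=C1OC2CCCCC2OC(=O)[C@@H](C=C2C=CC(=O)C=C2)[C@@H]1C=C1C=CC(=O)C=C1 | intermediate (not isolated)
8 | (1R,2R,5R,6R)-2,6-bis(4-hydroxyphenyl)-3,7-dioxabicyclo[3.3.0]octane-4,8-dione | Oc1ccc([C@@H]2OC(=O)[C@@H]3[C@H]2C(=O)O[C@H]3c2ccc(O)cc2)cc1 | intermediate
9 | (1R,2R,5R,6R)-2,6-bis(4-methoxyphenyl)-3,7-dioxabicyclo[3.3.0]octane-4,8-dione | COc1ccc([C@@H]2OC(=O)[C@@H]3[C@H]2C(=O)O[C@H]3c2ccc(OC)cc2)cc1 | intermediate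
10 | 5-fluorobenzene-1,3-diol | Oc1cc(O)cc(F)c1 | starting material
11 | 1,3-bis(benzyloxy)-5-fluorobenzene | Fc1cc(OCc2ccccc2)cc(OCc2ccccc2)c1 | intermediate
12 | 1,5-bis(benzyloxy)-2-bromo-3-fluorobenzene | Fc1cc(OCc2ccccc2)cc(OCc2ccccc2)c1Br | intermediate
13 | 1-fluoro-3,5-dimethoxybenzene | COc1cc(F)cc(OC)c1 | starting material
14 | 2-bromo-1-fluoro-3,5-dimethoxybenzene | COc1cc(F)c(Br)c(OC)c1 | intermediate
15 | [2,4-bis(benzyloxy)-6-fluorophenyl]lithium | [Li]c1c(F)cc(OCc2ccccc2)cc1OCc1ccccc1 | intermediate (not isolated)
16 | (3R,4R,5R)-4-[2,4-bis(benzyloxy)-6-fluorobenzoyl]-3-[(R)-hydroxy(4-methoxyphenyl)methyl]-5-(4-methoxyphenyl)oxolan-2-one (open form of the lactol) | COc1ccc([C@@H]2OC(=O)[C@H]([C@H]2C(=O)c2c(F)cc(OCc3ccccc3)cc2OCc2ccccc2)[C@@H](O)c2ccc(OC)cc2)cc1 | intermediate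
17 | (2-fluoro-4,6-dimethoxyphenyl)lithium | [Li]c1c(F)cc(OC)cc1OC | intermediate (not isolated)
18 | (2R,3R)-1-[2,4-bis(benzyloxy)-6-fluorophenyl]-4-(2-fluoro-4,6-dimethoxyphenyl)-2,3-bis[(R)-hydroxy(4-methoxyphenyl)methyl]butane-1,4-dione (open form of the bis-lactol) | COc1ccc([C@H](O)[C@H](C(=O)c2c(F)cc(OCc3ccccc3)cc2OCc2ccccc2)[C@@H](C(=O)c2c(F)cc(OC)cc2OC)[C@@H](O)c2ccc(OC)cc2)cc1 | intermediate
19 | (2R,3R)-5,7-bis(benzyloxy)-3-[(2R,3R)-5,7-dimethoxy-2-(4-methoxyphenyl)-4-oxo-3,4-dihydro-2H-chromen-3-yl]-2-(4-methoxyphenyl)-2,3-dihydro-4H-chromen-4-one | COc1ccc([C@@H]2Oc3cc(OCc4ccccc4)cc(OCc4ccccc4)c3C(=O)[C@@H]2[C@H]2C(=O)c3c(OC)cc(OC)cc3O[C@H]2c2ccc(OC)cc2)cc1 | intermediate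
20 | (2R,3R)-5,7-dihydroxy-3-[(2R,3R)-5-hydroxy-7-methoxy-2-(4-methoxyphenyl)-4-oxo-3,4-dihydro-2H-chromen-3-yl]-2-(4-methoxyphenyl)-2,3-dihydro-4H-chromen-4-one | COc1ccc([C@@H]2Oc3cc(O)cc(O)c3C(=O)[C@@H]2[C@H]2C(=O)c3c(O)cc(OC)cc3O[C@H]2c2ccc(OC)cc2)cc1 | target

## Step count and least certain steps

Total: 12 steps. Longest linear sequence: 9 steps (1, 2, 3, 4, 5, 9, 10, 11, 12). The aryl bromides 12 (2 steps) and 14 (1 step) are made in parallel.

**Step 4 (key step).**
- The two radical centres must close an eight-membered ring containing two ester groups that cannot both keep their preferred planar geometry. If this strain slows the 8–8' combination, coupling through ring positions or through the phenol oxygen, and coupling between molecules, would take over.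
- The unsubstituted 4-hydroxyphenyl group is harder to oxidise than the methoxylated phenols for which the reaction is known, so electron transfer may be slow.
- Facial selectivity may be low.
- Fallback: it sets out from 1 and returns at 8. The free acid 1 is dimerised without tether by FeCl3·6H2O in aqueous acetone under O2, the established reaction of 4-hydroxycinnamic acids. This should give the racemic exo,exo-dilactone, rac-2,6-bis(4-hydroxyphenyl)-3,7-dioxabicyclo[3.3.0]octane-4,8-dione F1. Preparative chromatography on a chiral stationary phase separates it into 8 and its enantiomer, the (1S,2S,5S,6S)-dilactone F2. Steps 1 to 3 then fall away.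

**Step 9.**
- Over-addition is the main danger: the second lactone carbonyl may react about as fast as the first, which gives a statistical mixture.
- The hindered aryllithium may also deprotonate C3 or C3'', followed by β-elimination of the carboxylate.
- Fallback: it sets out from 9 and returns at 20, and makes double addition the aim. An excess of 15 opens both lactones to the symmetric bis-adduct, (2R,3R)-1,4-bis[2,4-bis(benzyloxy)-6-fluorophenyl]-2,3-bis[(R)-hydroxy(4-methoxyphenyl)methyl]butane-1,4-dione F3. Double SNAr closure as in step 11 gives the tetra-O-benzyl biflavanone F4. Hydrogenolysis (H2, Pd/C, EtOAc) gives the 5,7,5'',7''-tetrahydroxy-4',4'''-dimethoxy biflavanone F5. One of its two equivalent, non-chelated 7-hydroxyls is then methylated with a limited amount of diazomethane, and unreacted F5 is recycled. The statistical step moves to the end, but 13, 14 and step 10 are no longer needed.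

**Step 11.**
- Each alkoxide of 18 is an aldolate, so retro-aldol cleavage of C2–C3 may compete with ring closure.
- Enolisation at C3 would epimerise it or lead to loss of water, and any surviving base would epimerise 19 to the trans series.
- Fallback: it sets out from 16 and returns at 19 without isolating 18, and makes no new compound. After the addition of 17 at −78 °C, N,N'-dimethylpropyleneurea is added and the mixture is warmed. The lithium lactolates open to lithium aldolates, in which lithium bridges alkoxide and ketone oxygen. This is the aldolate least prone to retro-aldol cleavage, and lithium assists the loss of fluoride. Neither the free β-hydroxy ketone nor a potassium alkoxide is ever present.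

**Step 12.**
- The Lewis acid may ionise the 4-methoxybenzylic C2–O1 bonds, with epimerisation or ring opening.
- The non-chelated methyl ethers may be cleaved in part on warming, and ring A may be C-benzylated.
- Fallback: it sets out from 19 and returns at 20, and separates the two tasks. Neutral hydrogenolysis (H2, Pd/C, EtOAc) removes the benzyl groups and gives the 5,7-dihydroxy-5'',7''-dimethoxy biflavanone F6. MgI2·OEt2 in toluene–ether then removes only the chelated 5''-methyl group.

## Further compounds

F1 | step 4 | rac-(1R,2R,5R,6R)-2,6-bis(4-hydroxyphenyl)-3,7-dioxabicyclo[3.3.0]octane-4,8-dione (racemate, both enantiomers) | Oc1ccc([C@@H]2OC(=O)[C@@H]3[C@H]2C(=O)O[C@H]3c2ccc(O)cc2)cc1.Oc1ccc([C@H]2OC(=O)[C@H]3[C@@H]2C(=O)O[C@@H]3c2ccc(O)cc2)cc1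
F2 | step 4 | (1S,2S,5S,6S)-2,6-bis(4-hydroxyphenyl)-3,7-dioxabicyclo[3.3.0]octane-4,8-dione | Oc1ccc([C@H]2OC(=O)[C@H]3[C@@H]2C(=O)O[C@@H]3c2ccc(O)cc2)cc1
F3 | step 9 | (2R,3R)-1,4-bis[2,4-bis(benzyloxy)-6-fluorophenyl]-2,3-bis[(R)-hydroxy(4-methoxyphenyl)methyl]butane-1,4-dione | COc1ccc([C@H](O)[C@H](C(=O)c2c(F)cc(OCc3ccccc3)cc2OCc2ccccc2)[C@@H](C(=O)c2c(F)cc(OCc3ccccc3)cc2OCc2ccccc2)[C@@H](O)c2ccc(OC)cc2)cc1
F4 | step 9 | (2R,3R,2''R,3''R)-5,7,5'',7''-tetrakis(benzyloxy)-4',4'''-dimethoxy-3,3''-biflavanone | COc1ccc([C@@H]2Oc3cc(OCc4ccccc4)cc(OCc4ccccc4)c3C(=O)[C@@H]2[C@H]2C(=O)c3c(OCc4ccccc4)cc(OCc4ccccc4)cc3O[C@H]2c2ccc(OC)cc2)cc1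
F5 | step 9 | (2R,3R,2''R,3''R)-5,7,5'',7''-tetrahydroxy-4',4'''-dimethoxy-3,3''-biflavanone | COc1ccc([C@@H]2Oc3cc(O)cc(O)c3C(=O)[C@@H]2[C@H]2C(=O)c3c(O)cc(O)cc3O[C@H]2c2ccc(OC)cc2)cc1
F0 | step 11 | none | none
F6 | step 12 | (2R,3R)-5,7-dihydroxy-3-[(2R,3R)-5,7-dimethoxy-2-(4-methoxyphenyl)-4-oxo-3,4-dihydro-2H-chromen-3-yl]-2-(4-methoxyphenyl)-2,3-dihydro-4H-chromen-4-one | COc1ccc([C@@H]2Oc3cc(O)cc(O)c3C(=O)[C@@H]2[C@H]2C(=O)c3c(OC)cc(OC)cc3O[C@H]2c2ccc(OC)cc2)cc1
A1 | alternative 1 | 2,5-bis(4-methoxyphenyl)furan | COc1ccc(-c2ccc(-c3ccc(OC)cc3)o2)cc1
A2 | alternative 1 | 3,5-bis(benzyloxy)-2-(hydroxymethyl)phenol | OCc1c(O)cc(OCc2ccccc2)cc1OCc1ccccc1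
A3 | alternative 1 | furan-bridged bis-ketal of the cis,cis-3,3''-biflavan, tetra-O-benzyl | COc1ccc([C@@]23Oc4cc(OCc5ccccc5)cc(OCc5ccccc5)c4C[C@@H]2[C@H]2Cc4c(OCc5ccccc5)cc(OCc5ccccc5)cc4O[C@@]2(c2ccc(OC)cc2)O3)cc1
A4 | alternative 2 | 3-{2-[2,4-bis(benzyloxy)-6-(4-methoxybenzyloxy)phenyl]-1-diazo-2-oxoethyl}-5-(benzyloxy)-7-methoxy-2-(4-methoxyphenyl)-4H-chromen-4-one | COc1ccc(COc2cc(OCc3ccccc3)cc(OCc3ccccc3)c2C(=O)C(=[N+]=[N-])c2c(-c3ccc(OC)cc3)oc3cc(OC)cc(OCc4ccccc4)c3c2=O)cc1
A5 | alternative 2 | (2R,3R)-cis-3-(flavon-3-yl)flavanone, tri-O-benzyl | COc1ccc([C@@H]2Oc3cc(OCc4ccccc4)cc(OCc4ccccc4)c3C(=O)[C@@H]2c2c(-c3ccc(OC)cc3)oc3cc(OC)cc(OCc4ccccc4)c3c2=O)cc1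
A6 | alternative 3 | 1-[3,5-bis(benzyloxy)-2-vinylphenoxy]-4-[3-(benzyloxy)-5-methoxy-2-vinylphenoxy]-1,4-bis(4-methoxyphenyl)but-2-yne, configured at both ether carbons as C2 and C2'' of 20 | COc1ccc([C@@H](C#C[C@@H](Oc2cc(OC)cc(OCc3ccccc3)c2C=C)c2ccc(OC)cc2)Oc2cc(OCc3ccccc3)cc(OCc3ccccc3)c2C=C)cc1
A7 | alternative 3 | 3,3''-bi(2-aryl-2H-chromene), tri-O-benzyl, C2 and C2'' as in 20 | COc1ccc([C@@H]2Oc3cc(OCc4ccccc4)cc(OCc4ccccc4)c3C=C2C2=Cc3c(OCc4ccccc4)cc(OC)cc3O[C@H]2c2ccc(OC)cc2)cc1
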